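If the second substrate sets how far a flask goes, the fraction of starting material left at the end should follow from its charge, so I tested that on the earlier runs.

| flask | starting material | second substrate | reagent | free catalyst | remark | time |
|---|---|---|---|---|---|---|
| delta | 0.19 M | 0.046 M | 0.228 M | 0.19 mM | run made earlier |  |
| zeta | 0.19 M | 0.093 M | 0.228 M | 0.19 mM | run made earlier |  |
| epsilon | 0.19 M | 0.19 M | 0.228 M | 0.19 mM | run made earlier |  |
| Tuesday's | 0.19 M | 0.0500 M | 0.228 M | 0.19 mM |  | 15 h |
| Monday's | 0.19 M | 0.100 M | 0.228 M | 0.19 mM |  | 15 h |
| Friday's | 0.19 M | 0.200 M | 0.228 M | 0.19 mM |  | 15 h |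

| run | time / h | target / % |
|---|---|---|
| delta | 0.833 | 25.0 |
| delta | 1.50 | 39.3 |
| delta | 3.00 | 60.6 |
| delta | 6.00 | 81.3 |
| delta | 10.0 | 90.4 |
| zeta | 0.833 | 23.4 |
| zeta | 1.50 | 35.6 |
| zeta | 3.00 | 52.2 |
| zeta | 6.00 | 66.5 |
| zeta | 10.0 | 72.7 |
| epsilon | 2.00 | 33.3 |
| epsilon | 4.00 | 41.9 |
| epsilon | 6.00 | 45.9 |
| epsilon | 8.00 | 47.7 |
| epsilon | 10.0 | 48.7 |

(scatter of a reading: 0.3 percentage points)

- "hardly changes" means that all values lie within two and a half points (for a concentration: within two and a half percent of the largest)

* amount of target at the end, in percent of the starting material charged for Tuesday's, Monday's, Friday's, in this order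
* the shape of the row from first to last (falls all the way / falls, then rises / rises all the way / rises, then falls / hardly changes)

From the last epsilon reading I kept 0.667 as the stall number, the natural logarithm of one over the fraction of starting material left, times the second substrate charged as a fraction of the starting material charged. I read it from epsilon because its last two readings differ by 1 percentage point, less than zeta, which reads 0.635 and still rose by 6.2 points over its last two readings. Dividing the stall number by each new fraction, I reckoned 92.1% for Tuesday's, 71.9% for Monday's and 47.0% for Friday's.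

The forecast, reckoned differently, gave 91.5%, 73% and 48.2%, shape: falls all the way, on the ground that the second substrate “acts as a poison, killing the catalyst and stalling the reaction”. Its Friday's value stands higher than mine by 1.2 points.

The flasks gave 92.4% on Tuesday's, 72.1% on Monday's and 47.9% on Friday's, shape: falls all the way.

    starting material + free catalyst ⇌ catalyst intermediate A (K = 190 M⁻¹, k = 2.17 M⁻¹ s⁻¹)
    reagent + catalyst intermediate A → free catalyst + target (k = 0.623 M⁻¹ s⁻¹)
    second substrate + free catalyst ⇌ catalyst intermediate B (K = 870 M⁻¹, k = 2.58 M⁻¹ s⁻¹)
    reagent + catalyst intermediate B → free catalyst + second product (k = 5.35 M⁻¹ s⁻¹)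
    second substrate + catalyst intermediate A → spent catalyst (k = 8.45 × 10⁻⁴ M⁻¹ s⁻¹)

At 15.0 h, Friday's held 95.6% of its catalyst as spent catalyst, the off-cycle form, with 5.31% of its reagent left, whereas Monday's held 59.2% as spent catalyst with 0.591% of its reagent, the limiting reagent there, left. Friday's end value gives a stall number of 0.686, against the 0.667 I kept. Carried to Monday's charge, the kept stall number gives 71.9% of target, where Monday's flask gave 72.1%.

The earlier runs and the new flask are calculated on assumed constants, and the scatter is random.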